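**Retrosynthetic overview**
1. Target 27 ← Shi epoxidation of the C10=C11 alkene and acetylation of the macrocyclic C14 alcohol 25.
2. 25 ← ring contraction: a 15-membered cyclic boronate (boron between C1 and C14) undergoes a 1,2-metallate shift that forms C14–C1, expels boron from the ring and sets C14. The boronate comes from the open-chain lactone 21.
3. 21 ← indium-mediated Barbier union at C7–C8 of allylic bromide 9 with the α-hydroxy aldehyde from 17. This builds the cis-α-methylene lactone and sets C7 and C8.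
4. 9 ← pent-4-yn-1-ol, allyl bromide, methyl 2-(bromomethyl)acrylate. 17 ← cis-but-2-ene, 2,2-dimethoxyacetaldehyde, 2,3-dibromopropene.
5. Ring order: butyrolactone, then the transient 15-membered boracycle, then the 14-membered carbocycle, then the oxirane.

Assumption and conventions: the SMILES fixes the target as the (5S,6R,7R,8S,10R,11R,14R) isomer in the ring numbering used here: C1 (bearing exocyclic C1′H2), C2–C4 CH2, C5 CHMe, C6 CHOAc, C7 CH–O(lactone), C8 lactone CH, C9 CH2, C10/C11 epoxide, C12–C13 CH2, C14 CHOAc, lactone carbons C15 (=C17H2) and C16 (C=O). TIB = 2,4,6-triisopropylbenzoyl, Bpin = 4,4,5,5-tetramethyl-1,3,2-dioxaborolan-2-yl, Ipc = isopinocampheyl, Tol = p-tolyl.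

**Route**

Step 1
Reactants: 1 pent-4-yn-1-ol
Product: 2 pent-4-yn-1-yl 2,4,6-triisopropylbenzoate
Conditions: TIBCl, pyridine, DMAP (cat.), CH2Cl2, 0 °C to reflux
Reagents that add atoms: 2,4,6-triisopropylbenzoyl chloride, CC(C)c1cc(C(C)C)c(C(Cl)=O)c(C(C)C)c1
Why: Acylation of the primary alcohol (nucleophilic acyl substitution) installs the hindered TIB ester, which later directs α-lithiation and acts as the leaving group; no stereocentre is formed.

Step 2
Reactants: 2 pent-4-yn-1-yl 2,4,6-triisopropylbenzoate; 3 allyl bromide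
Product: 5 (4E)-4-methylocta-4,7-dien-1-yl 2,4,6-triisopropylbenzoate, via alkenyldimethylalane 4 (not isolated)
Conditions: Me3Al (2.5 equiv), Cp2ZrCl2 (20 mol %), H2O (1 equiv), CH2Cl2, −20 °C to rt; then 3, Pd(PPh3)4 (5 mol %), THF, rt
Reagents that add atoms: trimethylaluminium, C[Al](C)C
Why: Negishi zirconium-catalysed syn-methylalumination of the terminal alkyne gives the (E)-alkenylalane, and palladium-catalysed cross-coupling with allyl bromide proceeds with retention, fixing the E-trisubstituted C10=C11 alkene; the hindered TIB ester is inert to Me3Al.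

Step 3
Reactants: 5 (4E)-4-methylocta-4,7-dien-1-yl 2,4,6-triisopropylbenzoate
Product: 7 (1S,4E)-4-methyl-1-[(S)-p-tolylsulfinyl]octa-4,7-dien-1-yl 2,4,6-triisopropylbenzoate, via α-lithio TIB ester 6 (not isolated)
Conditions: s-BuLi, (−)-sparteine, Et2O, −78 °C, 5 h; then cannulate into (1R,2S,5R)-menthyl (S)-p-toluenesulfinate, THF, −78 °C; aq. NH4Cl
Reagents that add atoms: (1R,2S,5R)-(−)-menthyl (S)-p-toluenesulfinate, C[C@@H]1CC[C@H]([C@@H](C1)O[S@](=O)c2ccc(C)cc2)C(C)C
Why: Hoppe-type sparteine-mediated asymmetric deprotonation removes the pro-S α-hydrogen (the chiral base sets C14), and the configurationally stable organolithium is sulfinylated with retention at carbon and inversion at sulfur (Andersen sulfoxide synthesis) to give a bench-stable carbenoid precursor.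

Step 4
Reactants: 7 (1S,4E)-4-methyl-1-[(S)-p-tolylsulfinyl]octa-4,7-dien-1-yl 2,4,6-triisopropylbenzoate; 8 methyl 2-(bromomethyl)acrylate
Product: 9 methyl (2Z,5E,9S)-2-(bromomethyl)-6-methyl-9-[(S)-p-tolylsulfinyl]-9-(2,4,6-triisopropylbenzoyloxy)nona-2,5-dienoate
Conditions: 8 (4 equiv), Hoveyda–Grubbs II (10 mol %), 1,4-benzoquinone (10 mol %), CH2Cl2, 40 °C
Reagents that add atoms: none
Why: Olefin cross-metathesis of the only monosubstituted alkene with the 1,1-disubstituted acrylate gives the trisubstituted enoate with the ester trans to the chain (thermodynamic isomer, 2Z by CIP), which is the 2-(bromomethyl)alk-2-enoate needed for the Barbier step.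

Step 5
Reactants: 10 cis-but-2-ene; 11 2,2-dimethoxyacetaldehyde
Product: 13 (2R,3S)-1,1-dimethoxy-3-methylpent-4-en-2-ol, via (Z)-crotylbis(isopinocampheyl)borane 12 (not isolated)
Conditions: KOt-Bu, n-BuLi, THF, −78 to −45 °C; (+)-Ipc2BOMe, −78 °C; BF3·OEt2; anhydrous 11, −78 °C; then NaOH, H2O2
Reagents that add atoms: none
Why: Brown asymmetric crotylboration: the (Z)-crotylborane reacts through a chair Zimmerman–Traxler transition state to give the syn product, and the Ipc ligands derived from (−)-α-pinene select the aldehyde face that gives (2R,3S), setting C5 and C6.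

Step 6
Reactants: 13 (2R,3S)-1,1-dimethoxy-3-methylpent-4-en-2-ol; 14 2,3-dibromoprop-1-ene
Product: 16 (2R,3S)-7-bromo-1,1-dimethoxy-3-methyloct-7-en-2-ol, via B-alkyl-9-BBN adduct 15 (not isolated)
Conditions: 9-BBN-H (2.2 equiv, one equivalent caps the hydroxyl), THF, 0 to 50 °C; then 14, CuOAc (10 mol %), KOt-Bu, THF, rt
Reagents that add atoms: none
Why: Anti-Markovnikov hydroboration of the terminal alkene followed by copper-catalysed allyl–alkyl coupling of the B-alkyl-9-BBN with 2,3-dibromopropene (SN2 and SN2′ give the same product) builds the C2–C3 bond and delivers the 2-bromo-1-alkene without touching the stereocentres.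

Step 7
Reactants: 16 (2R,3S)-7-bromo-1,1-dimethoxy-3-methyloct-7-en-2-ol
Product: 17 (2R,3S)-1,1-dimethoxy-3-methyl-7-(4,4,5,5-tetramethyl-1,3,2-dioxaborolan-2-yl)oct-7-en-2-ol
Conditions: B2pin2, PdCl2(PPh3)2 (3 mol %), PPh3, KOPh, toluene, 50 °C
Reagents that add atoms: bis(pinacolato)diboron, CC1(C)OB(OC1(C)C)B1OC(C)(C)C(C)(C)O1
Why: Miyaura borylation of the 1,1-disubstituted alkenyl bromide; the weak phenoxide base avoids Suzuki homocoupling and tolerates the free alcohol and the acetal.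

Step 8
Reactants: 17 (2R,3S)-1,1-dimethoxy-3-methyl-7-(pinacolboryl)oct-7-en-2-ol; 9 methyl (2Z,5E,9S)-2-(bromomethyl)-6-methyl-9-[(S)-p-tolylsulfinyl]-9-(2,4,6-triisopropylbenzoyloxy)nona-2,5-dienoate
Product: 20 (5S,6R,7R,8S,10E,14S)-1,14-seco hydroxy lactone (C6–OH; cis-fused 7,16-olide with C15=C17H2; C1 alkenyl-Bpin; C14 bearing OTIB and (S)-S(O)Tol), via α-hydroxy aldehyde 18 (not isolated), via syn,syn-hydroxy ester 19 (not isolated)
Conditions: 1 M HCl, THF, rt; NaHCO3 to pH 6; 9, In powder, THF–H2O (1:1), rt; pinacol work-up; then p-TsOH (cat.), CH2Cl2, rt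
Reagents that add atoms: water, O
Why: Indium-mediated Barbier allylation in water of the free α-hydroxy aldehyde: chelation of indium by the C6 hydroxyl and the carbonyl gives the 6,7-syn diol, the geometrically fixed (Z)-allylindium reacts through a cyclic transition state to give 7,8-syn, and the γ-hydroxy ester lactonises to the cis-fused α-methylene-γ-butyrolactone, setting C7 and C8.

Step 9
Reactants: 20 (5S,6R,7R,8S,10E,14S)-1,14-seco hydroxy lactone
Product: 21 (5S,6R,7R,8S,10E,14S)-1,14-seco acetoxy lactone (as 20 with C6–OAc)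
Conditions: Ac2O, pyridine, DMAP (cat.), CH2Cl2, 0 °C
Reagents that add atoms: acetic anhydride, CC(=O)OC(C)=O
Why: DMAP-catalysed acylation of the only free hydroxyl installs the C6 acetate of the target and removes the acidic proton before the organomagnesium step.

Step 10
Reactants: 21 (5S,6R,7R,8S,10E,14S)-1,14-seco acetoxy lactone
Product: 25 (5S,6R,7R,8S,10E,14R)-6-acetoxy-14-hydroxy macrocyclic lactone (14-membered carbocycle with C1=C1′H2 and C10=C11), via magnesium carbenoid 22 (not isolated), via cyclic boronate complex 23 (not isolated), via macrocyclic allylic boronic ester 24 (not isolated)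
Conditions: i-PrMgCl·LiCl (1.3 equiv), THF (2 mM), −78 °C, then warm to 40 °C; then H2O2, aq. NaHCO3, 0 °C
Reagents that add atoms: hydrogen peroxide, OO
Why: Proposed new method: a macrocyclising, ring-contracting 1,2-metallate shift in which sulfoxide–magnesium exchange at −78 °C (faster than Grignard attack on acetate, lactone or Bpin) unmasks the α-acyloxyalkylmagnesium carbenoid 22 with retention at C14, intramolecular capture by the alkenyl-Bpin at high dilution gives the 15-membered cyclic boronate 23, and on warming C1 migrates from boron to C14 anti to the departing TIB carboxylate (inversion), expelling boron from the ring to leave the 14-membered carbocycle as allylic boronic ester 24, which is oxidised with retention to the (14R)-alcohol; the closest known reaction type is the intermolecular reagent-controlled homologation of boronic esters with magnesium carbenoids from α-sulfinyl benzoates under Barbier conditions (Matteson-type 1,2-migration), which has not been used intramolecularly to contract a macrocyclic boronate.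

Step 11
Reactants: 25 (5S,6R,7R,8S,10E,14R)-6-acetoxy-14-hydroxy macrocyclic lactone
Product: 26 (5S,6R,7R,8S,10E,14R)-6,14-diacetoxy macrocyclic lactone
Conditions: Ac2O, Et3N, DMAP (cat.), CH2Cl2, rt
Reagents that add atoms: acetic anhydride, CC(=O)OC(C)=O
Why: DMAP-catalysed acylation of the secondary allylic alcohol proceeds with retention at C14 and completes the diacetate.

Step 12
Reactants: 26 (5S,6R,7R,8S,10E,14R)-6,14-diacetoxy macrocyclic lactone
Product: 27 target CNP0323853.1, the (5S,6R,7R,8S,10R,11R,14R)-6,14-diacetoxy-10,11-epoxy macrocyclic lactone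
Conditions: Shi ketone (D-fructose-derived, 30 mol %), Oxone, K2CO3, Bu4NHSO4, MeCN–dimethoxymethane/aq. borate buffer (pH 10.5), 0 °C
Reagents that add atoms: potassium peroxymonosulfate (Oxone), [K+].[O-]S(=O)(=O)OO
Why: Shi asymmetric epoxidation (chiral dioxirane, spiro transition state) is chemoselective for the only electron-rich trisubstituted alkene over the allylic-acetate 1,1-alkene and the acrylate, and the D-fructose-derived ketone gives the (R,R)-epoxide of E-trisubstituted alkenes, here (10R,11R).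

**Compound list**
1 | pent-4-yn-1-ol | C#CCCCO | starting material
2 | pent-4-yn-1-yl 2,4,6-triisopropylbenzoate | C#CCCCOC(=O)c1c(C(C)C)cc(C(C)C)cc1C(C)C | intermediate
3 | allyl bromide | C=CCBr | starting material
4 | dimethyl[(1E)-2-methyl-5-(TIB-oxy)pent-1-en-1-yl]alane | C[Al](C)/C=C(\C)CCCOC(=O)c1c(C(C)C)cc(C(C)C)cc1C(C)C | intermediate
5 | (4E)-4-methylocta-4,7-dien-1-yl 2,4,6-triisopropylbenzoate | C=CC/C=C(\C)CCCOC(=O)c1c(C(C)C)cc(C(C)C)cc1C(C)C | intermediate
6 | (1S,4E)-1-lithio-4-methylocta-4,7-dien-1-yl 2,4,6-triisopropylbenzoate ((−)-sparteine complex) | C=CC/C=C(\C)CC[C@@H](OC(=O)c1c(C(C)C)cc(C(C)C)cc1C(C)C)[Li] | intermediate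
7 | (1S,4E)-4-methyl-1-[(S)-p-tolylsulfinyl]octa-4,7-dien-1-yl 2,4,6-triisopropylbenzoate | C=CC/C=C(\C)CC[C@@H](OC(=O)c1c(C(C)C)cc(C(C)C)cc1C(C)C)[S@@](=O)c1ccc(C)cc1 | intermediate
8 | methyl 2-(bromomethyl)acrylate | COC(=O)C(=C)CBr | starting material
9 | methyl (2Z,5E,9S)-2-(bromomethyl)-6-methyl-9-[(S)-p-tolylsulfinyl]-9-(2,4,6-triisopropylbenzoyloxy)nona-2,5-dienoate | COC(=O)/C(CBr)=C/C/C=C(\C)CC[C@@H](OC(=O)c1c(C(C)C)cc(C(C)C)cc1C(C)C)[S@@](=O)c1ccc(C)cc1 | intermediate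
10 | cis-but-2-ene | C/C=C\C | starting material
11 | 2,2-dimethoxyacetaldehyde | COC(OC)C=O | starting material
12 | (Z)-but-2-enylbis(isopinocampheyl)borane (Ipc from (−)-α-pinene) | C/C=C\CB([C@H]1C[C@H]2C[C@@H]([C@@H]1C)C2(C)C)[C@H]1C[C@H]2C[C@@H]([C@@H]1C)C2(C)C | intermediate
13 | (2R,3S)-1,1-dimethoxy-3-methylpent-4-en-2-ol | C=C[C@H](C)[C@@H](O)C(OC)OC | intermediate
14 | 2,3-dibromoprop-1-ene | C=C(Br)CBr | starting material
15 | 9-[(3S,4R)-5,5-dimethoxy-3-methyl-4-(9-BBN-oxy)pentyl]-9-borabicyclo[3.3.1]nonane | B1(CC[C@H](C)[C@@H](OB2C3CCCC2CCC3)C(OC)OC)C2CCCC1CCC2 | intermediate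
16 | (2R,3S)-7-bromo-1,1-dimethoxy-3-methyloct-7-en-2-ol | C=C(Br)CCC[C@H](C)[C@@H](O)C(OC)OC | intermediate
17 | (2R,3S)-1,1-dimethoxy-3-methyl-7-(pinacolboryl)oct-7-en-2-ol | C=C(B1OC(C)(C)C(C)(C)O1)CCC[C@H](C)[C@@H](O)C(OC)OC | intermediate
18 | (2R,3S)-2-hydroxy-3-methyl-7-(pinacolboryl)oct-7-enal | C=C(B1OC(C)(C)C(C)(C)O1)CCC[C@H](C)[C@@H](O)C=O | intermediate
19 | methyl ester of the (5S,6R,7R,8S,14S)-6,7-dihydroxy open-chain acid (C7–C8 bond formed; C15=C17H2; C1 Bpin; C14 OTIB/S(O)Tol) | C=C(B1OC(C)(C)C(C)(C)O1)CCC[C@H](C)[C@@H](O)[C@H](O)[C@@H](C/C=C(\C)CC[C@@H](OC(=O)c1c(C(C)C)cc(C(C)C)cc1C(C)C)[S@@](=O)c1ccc(C)cc1)C(=C)C(=O)OC | intermediate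
20 | (5S,6R,7R,8S,10E,14S)-1,14-seco hydroxy lactone | C=C(B1OC(C)(C)C(C)(C)O1)CCC[C@H](C)[C@@H](O)[C@@H]1OC(=O)C(=C)[C@@H]1C/C=C(\C)CC[C@@H](OC(=O)c1c(C(C)C)cc(C(C)C)cc1C(C)C)[S@@](=O)c1ccc(C)cc1 | intermediate
21 | (5S,6R,7R,8S,10E,14S)-1,14-seco acetoxy lactone | C=C(B1OC(C)(C)C(C)(C)O1)CCC[C@H](C)[C@@H](OC(C)=O)[C@@H]1OC(=O)C(=C)[C@@H]1C/C=C(\C)CC[C@@H](OC(=O)c1c(C(C)C)cc(C(C)C)cc1C(C)C)[S@@](=O)c1ccc(C)cc1 | intermediate
22 | (14S)-α-(TIB-oxy)alkylmagnesium chloride carbenoid of 21 | C=C(B1OC(C)(C)C(C)(C)O1)CCC[C@H](C)[C@@H](OC(C)=O)[C@@H]1OC(=O)C(=C)[C@@H]1C/C=C(\C)CC[C@@H](OC(=O)c1c(C(C)C)cc(C(C)C)cc1C(C)C)[Mg]Cl | intermediate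
23 | 15-membered cyclic pinacol boronate complex (B bonded to C1 and C14; C14 still bearing OTIB), chloromagnesium salt | C=C1CCC[C@H](C)[C@@H](OC(C)=O)[C@@H]2OC(=O)C(=C)[C@@H]2C/C=C(\C)CC[C@@H](OC(=O)c2c(C(C)C)cc(C(C)C)cc2C(C)C)[B-]13OC(C)(C)C(C)(C)O3.[Mg+]Cl | intermediate
24 | (5S,6R,7R,8S,10E,14R)-6-acetoxy-14-(pinacolboryl) macrocyclic lactone | C=C1CCC[C@H](C)[C@@H](OC(C)=O)[C@@H]2OC(=O)C(=C)[C@@H]2C/C=C(\C)CC[C@H]1B1OC(C)(C)C(C)(C)O1 | intermediate
25 | (5S,6R,7R,8S,10E,14R)-6-acetoxy-14-hydroxy macrocyclic lactone | C=C1CCC[C@H](C)[C@@H](OC(C)=O)[C@@H]2OC(=O)C(=C)[C@@H]2C/C=C(\C)CC[C@H]1O | intermediate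
26 | (5S,6R,7R,8S,10E,14R)-6,14-diacetoxy macrocyclic lactone | C=C1CCC[C@H](C)[C@@H](OC(C)=O)[C@@H]2OC(=O)C(=C)[C@@H]2C/C=C(\C)CC[C@H]1OC(C)=O | intermediate
27 | CNP0323853.1, (5S,6R,7R,8S,10R,11R,14R)-6,14-diacetoxy-10,11-epoxy macrocyclic α-methylene lactone | C=C1CCC[C@H](C)[C@@H](OC(C)=O)[C@@H]2OC(=O)C(=C)[C@@H]2C[C@H]2O[C@]2(C)CC[C@H]1OC(C)=O | target

**Totals**
Total step count: 12. Longest linear sequence: 9 steps (steps 1–4, then 8–12).

**Three steps most likely to fail**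

Step 10 (the proposed ring contraction). Risks are oligomerisation, slow exchange at high dilution and attack of the carbenoid or Grignard reagent on the acrylate. The fallback uses known chemistry, sets out from 5 and 17 and comes back at 26; it makes the two unions in the reverse order, so the 1,2-metallate shift is the ordinary intermolecular lithiation–borylation and the ring is closed by a conventional intramolecular Barbier allylation. Compound 17 is silylated (TESCl, imidazole) to the triethylsilyl ether of 17 F1. Compound 5 is lithiated as in step 3 to 6, which is borylated with F1 and, after MgBr2·OEt2-promoted 1,2-migration, gives the acyclic (14R)-allylic boronic ester F2. Oxidation (H2O2, NaOH) gives the acyclic (14R)-allylic alcohol F3, and Ac2O gives the C14 acetate F4. Cross-metathesis of F4 with 8 gives the 2-(bromomethyl)enoate F5. Aqueous HCl in THF cleaves acetal and silyl ether to the hydroxy aldehyde F6, which is cyclised with indium in THF–water at 2 mM and lactonised (TsOH) to the macrocyclic 6-hydroxy-14-acetoxy lactone F7. Acetylation of F7 gives 26.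

Step 8 (one-pot acetal hydrolysis, chelation-controlled Barbier coupling and lactonisation). Risks are erosion of the syn,syn selectivity and δ-lactone formation. The fallback sets out from 9 and 17 and comes back at 20; it replaces the aqueous Barbier reaction by a Lewis-acid-chelated allylstannane addition. Compound 17 is protected (PMB trichloroacetimidate, cat. La(OTf)3) as the PMB ether of 17 F8, and the acetal is hydrolysed (LiBF4, wet MeCN) to the α-(p-methoxybenzyloxy) aldehyde F9. Compound 9 is converted (Bu3SnSnBu3, Pd2(dba)3 cat., THF) into the allylstannane F10. MgBr2·OEt2-mediated addition of F10 to F9 (Keck-type chelation control, open transition state, CH2Cl2, −20 °C) and acid lactonisation give the PMB-protected cis-lactone F11. DDQ (CH2Cl2, pH 7 buffer) removes the PMB group to give 20.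

Step 4 (cross-metathesis with a 1,1-disubstituted bromomethyl acrylate in the presence of a sulfoxide). Risks are low conversion and alkene isomerisation. The fallback sets out from 2 and comes back at 9; it builds the enoate by carbonyl chemistry. The alane 4 (from 2 as in step 2) is turned into its ate complex (n-BuLi) and opened with ethylene oxide to the homoallylic alcohol F12. TBSCl and imidazole give the silyl ether F13, and lithiation–sulfinylation as in step 3 gives the α-sulfinyl TIB ester F14. HF·pyridine gives the alcohol F15, and Dess–Martin oxidation gives the β,γ-unsaturated aldehyde F16. Vinylalumination (methyl propiolate, DIBAL-H, NMO, THF) gives the Baylis–Hillman-type alcohol F17 as a mixture of carbinol epimers, and PBr3 (SN2′, Et2O, 0 °C) gives 9.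

**Further compounds**
F1 | step 10 | (2R,3S)-1,1-dimethoxy-3-methyl-7-(pinacolboryl)-2-(triethylsilyloxy)oct-7-ene | C=C(B1OC(C)(C)C(C)(C)O1)CCC[C@H](C)[C@@H](O[Si](CC)(CC)CC)C(OC)OC
F2 | step 10 | acyclic (14R)-allylic boronic ester (C14–C1 bond formed; C8 terminal vinyl; C6 OTES; C7 dimethyl acetal) | C=CC/C=C(\C)CC[C@@H](B1OC(C)(C)C(C)(C)O1)C(=C)CCC[C@H](C)[C@@H](O[Si](CC)(CC)CC)C(OC)OC
F3 | step 10 | acyclic (14R)-allylic alcohol | C=CC/C=C(\C)CC[C@@H](O)C(=C)CCC[C@H](C)[C@@H](O[Si](CC)(CC)CC)C(OC)OC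
F4 | step 10 | acyclic (14R)-allylic acetate | C=CC/C=C(\C)CC[C@@H](OC(C)=O)C(=C)CCC[C@H](C)[C@@H](O[Si](CC)(CC)CC)C(OC)OC
F5 | step 10 | methyl (2Z)-2-(bromomethyl)enoate with C14 OAc, C6 OTES and C7 dimethyl acetal | COC(=O)/C(CBr)=C/C/C=C(\C)CC[C@@H](OC(C)=O)C(=C)CCC[C@H](C)[C@@H](O[Si](CC)(CC)CC)C(OC)OC
F6 | step 10 | α-hydroxy aldehyde bromide (C14 OAc) | COC(=O)/C(CBr)=C/C/C=C(\C)CC[C@@H](OC(C)=O)C(=C)CCC[C@H](C)[C@@H](O)C=O
F7 | step 10 | (5S,6R,7R,8S,10E,14R)-14-acetoxy-6-hydroxy macrocyclic lactone | C=C1CCC[C@H](C)[C@@H](O)[C@@H]2OC(=O)C(=C)[C@@H]2C/C=C(\C)CC[C@H]1OC(C)=O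
F8 | step 8 | (2R,3S)-1,1-dimethoxy-2-(4-methoxybenzyloxy)-3-methyl-7-(pinacolboryl)oct-7-ene | C=C(B1OC(C)(C)C(C)(C)O1)CCC[C@H](C)[C@@H](OCc1ccc(OC)cc1)C(OC)OC
F9 | step 8 | (2R,3S)-2-(4-methoxybenzyloxy)-3-methyl-7-(pinacolboryl)oct-7-enal | C=C(B1OC(C)(C)C(C)(C)O1)CCC[C@H](C)[C@@H](OCc1ccc(OC)cc1)C=O
F10 | step 8 | methyl (2Z,5E,9S)-6-methyl-9-[(S)-p-tolylsulfinyl]-2-[(tributylstannyl)methyl]-9-(TIB-oxy)nona-2,5-dienoate | COC(=O)/C(C[Sn](CCCC)(CCCC)CCCC)=C/C/C=C(\C)CC[C@@H](OC(=O)c1c(C(C)C)cc(C(C)C)cc1C(C)C)[S@@](=O)c1ccc(C)cc1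
F11 | step 8 | 6-O-PMB ether of 20 | C=C(B1OC(C)(C)C(C)(C)O1)CCC[C@H](C)[C@@H](OCc1ccc(OC)cc1)[C@@H]1OC(=O)C(=C)[C@@H]1C/C=C(\C)CC[C@@H](OC(=O)c1c(C(C)C)cc(C(C)C)cc1C(C)C)[S@@](=O)c1ccc(C)cc1
F12 | step 4 | (4E)-8-hydroxy-4-methyloct-4-en-1-yl 2,4,6-triisopropylbenzoate | OCC/C=C(\C)CCCOC(=O)c1c(C(C)C)cc(C(C)C)cc1C(C)C
F13 | step 4 | (4E)-8-(tert-butyldimethylsilyloxy)-4-methyloct-4-en-1-yl 2,4,6-triisopropylbenzoate | CC(C)(C)[Si](C)(C)OCC/C=C(\C)CCCOC(=O)c1c(C(C)C)cc(C(C)C)cc1C(C)C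
F14 | step 4 | (1S,4E)-8-(tert-butyldimethylsilyloxy)-4-methyl-1-[(S)-p-tolylsulfinyl]oct-4-en-1-yl 2,4,6-triisopropylbenzoate | CC(C)(C)[Si](C)(C)OCC/C=C(\C)CC[C@@H](OC(=O)c1c(C(C)C)cc(C(C)C)cc1C(C)C)[S@@](=O)c1ccc(C)cc1
F15 | step 4 | (1S,4E)-8-hydroxy-4-methyl-1-[(S)-p-tolylsulfinyl]oct-4-en-1-yl 2,4,6-triisopropylbenzoate | OCC/C=C(\C)CC[C@@H](OC(=O)c1c(C(C)C)cc(C(C)C)cc1C(C)C)[S@@](=O)c1ccc(C)cc1
F16 | step 4 | (1S,4E)-4-methyl-8-oxo-1-[(S)-p-tolylsulfinyl]oct-4-en-1-yl 2,4,6-triisopropylbenzoate | O=CC/C=C(\C)CC[C@@H](OC(=O)c1c(C(C)C)cc(C(C)C)cc1C(C)C)[S@@](=O)c1ccc(C)cc1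
F17 | step 4 | methyl (5E,9S)-3-hydroxy-6-methyl-2-methylidene-9-[(S)-p-tolylsulfinyl]-9-(TIB-oxy)non-5-enoate (both C3 epimers) | COC(=O)C(=C)C(O)C/C=C(\C)CC[C@@H](OC(=O)c1c(C(C)C)cc(C(C)C)cc1C(C)C)[S@@](=O)c1ccc(C)cc1
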